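Numbering: C1 (quaternary oxirane carbon), C2 (oxirane CH), C3=C4, C5 (CHOBz), C6 (CHOH), C7 (exocyclic CH2). The route rests on the C1–C7 bond. Carbocycle C1–C6 and C7 are first assembled as one seven-membered carbocycle, the furan/alkoxyallyl-cation (4+3) adduct, in which C7 is the ketone carbon and the furan oxygen bridges C2 and C5. Wolff rearrangement of the derived α-diazoketone shifts C6 from C7 to C1 with retention. This contracts the ring to C1–C6 and expels C7 as the ester carbon in one operation. Bridge β-elimination then unveils the trans-5,6-diol diene, and hydroxyl-directed epoxidation of C1=C2 completes the target.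

Key step: step 5

Assumption: the (R)-configured 1-(2-naphthyl)ethyl group is taken to expose the cation face that leads to (1S,2R,5S)-6. If the sense of induction is the opposite one, the equally available (S)-alcohol is used and nothing else changes.

Step 1
Reactants: 1 1,1-dimethoxypropan-2-one (methylglyoxal dimethyl acetal); 2 (R)-1-(naphthalen-2-yl)ethanol
Product: 3 1-methoxy-1-[(R)-1-(naphthalen-2-yl)ethoxy]propan-2-one (both epimers at the acetal carbon)
Conditions: PPTS (cat.), 1 in excess, cyclohexane, reflux, 4 Å MS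
Reagents that add atoms: none
Why: Acid-catalysed transacetalisation, driven by removal of methanol, exchanges one methoxy group for the chiral alkoxy group; the new acetal centre forms as both epimers and is planarised in step 3.

Step 2
Reactants: 3 1-methoxy-1-[(R)-1-(naphthalen-2-yl)ethoxy]propan-2-one
Product: 4 triethyl({3-methoxy-3-[(R)-1-(naphthalen-2-yl)ethoxy]prop-1-en-2-yl}oxy)silane
Conditions: LDA, THF, −78 °C; TESCl
Reagents that add atoms: chlorotriethylsilane, CC[Si](Cl)(CC)CC
Why: Kinetic deprotonation of the methyl ketone at the unhindered CH3 and O-silylation (silyl enol ether formation) give the 2-silyloxyallyl acetal, with no new stereocentre.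

Step 3
Reactants: 4 triethyl({3-methoxy-3-[(R)-1-(naphthalen-2-yl)ethoxy]prop-1-en-2-yl}oxy)silane; 5 furan
Product: 6 (1S,2R,5S)-2-[(R)-1-(naphthalen-2-yl)ethoxy]-8-oxabicyclo[3.2.1]oct-6-en-3-one (alkoxy group equatorial, trans to the oxygen bridge on the seven-membered carbocycle)
Conditions: TMSOTf (10 mol %), furan (excess), CH2Cl2, −95 °C; chromatography
Reagents that add atoms: none
Why: Silyl-triflate ionisation of the smaller methoxy group gives a 1-alkoxy-2-silyloxyallyl cation that adds to furan in a (4+3) cycloaddition through the compact arrangement, which places the alkoxy group equatorial, while the naphthyl group stacked over one face of the cation sets the absolute configuration of C2, C5 and C6.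

Step 4
Reactants: 6 (1S,2R,5S)-2-[(R)-1-(naphthalen-2-yl)ethoxy]-8-oxabicyclo[3.2.1]oct-6-en-3-one
Product: 8 (1R,4R,5S)-2-diazo-4-[(R)-1-(naphthalen-2-yl)ethoxy]-8-oxabicyclo[3.2.1]oct-6-en-3-one, via the C1-trifluoroacetyl derivative of 6 (enolised 1,3-diketone) 7 (not isolated)
Conditions: LiHMDS, THF, −78 °C; CF3CO2CH2CF3; aq. HCl wash; then 4-acetamidobenzenesulfonyl azide, Et3N, H2O (1 equiv), MeCN, rt
Reagents that add atoms: 2,2,2-trifluoroethyl trifluoroacetate, O=C(OCC(F)(F)F)C(F)(F)F (CF3CO group of 7); 4-acetamidobenzenesulfonyl azide, CC(=O)Nc1ccc(cc1)S(=O)(=O)N=[N+]=[N-] (N2 of 8)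
Why: Deacylative Regitz diazo transfer: the kinetic enolate forms at the unsubstituted C1H2 and not at the alkoxy-bearing C6, C-trifluoroacetylation activates this carbon, and the sulfonyl azide delivers N2 while the trifluoroacetyl group leaves on the sulfonamide, so that no stereocentre is touched.

Step 5
Reactants: 8 (1R,4R,5S)-2-diazo-4-[(R)-1-(naphthalen-2-yl)ethoxy]-8-oxabicyclo[3.2.1]oct-6-en-3-one
Product: 10 methyl (1R,3S,4S)-3-endo-[(R)-1-(naphthalen-2-yl)ethoxy]-7-oxabicyclo[2.2.1]hept-5-ene-2-carboxylate (both epimers at the ester-bearing carbon C1, a centre that is lost in step 7), via the ring-contracted ketene 9 (not isolated)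
Conditions: hν (365 nm LED), MeOH, 0 °C
Reagents that add atoms: methanol, CO
Why: Excitation of the s-cis-locked cyclic α-diazoketone expels N2 with concerted 1,2-shift of C6 from the carbonyl carbon C7 to the diazo carbon C1 (Wolff rearrangement), giving ketene 9, which methanol traps as the ester. The closest known reaction type is the photochemical Wolff ring contraction of cyclic and bridged bicyclic 2-diazoketones to the next lower cycloalkanecarboxylates. No ring is closed by cyclisation: the seven-membered carbocycle C1–C7–C6–C5–C4–C3–C2 becomes the six-membered carbocycle C1–C6 by a suprafacial 1,2-alkyl shift, while the oxygen bridge C2–O–C5 stays in place. C6 migrates with retention, so its equatorial alkoxy group ends endo, trans to the bridge oxygen on C5; C2 and C5 are untouched, and the new centre C1 (ketene protonation) forms as a mixture that step 7 erases. The 1,2-shift must beat O–H insertion and sensitised triplet chemistry: only C6 can migrate, a 1,2-H shift from bridgehead C2 would give an anti-Bredt alkene, and 365 nm light is absorbed by the diazoketone but not by the naphthalene.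

Step 6
Reactants: 10 methyl (1R,3S,4S)-3-endo-[(R)-1-(naphthalen-2-yl)ethoxy]-7-oxabicyclo[2.2.1]hept-5-ene-2-carboxylate
Product: 11 methyl (1R,3S,4S)-3-endo-hydroxy-7-oxabicyclo[2.2.1]hept-5-ene-2-carboxylate (both C1 epimers)
Conditions: DDQ, CH2Cl2/pH 7 buffer, 0 °C to rt
Reagents that add atoms: none
Why: DDQ abstracts the doubly activated naphthylic hydride (oxidative cleavage of a naphthylmethyl-type ether) and water hydrolyses the oxocarbenium ion, which frees the C6 hydroxyl with its C–O bond intact under neutral conditions that spare ester, alkene and bridge.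

Step 7
Reactants: 11 methyl (1R,3S,4S)-3-endo-hydroxy-7-oxabicyclo[2.2.1]hept-5-ene-2-carboxylate
Product: 13 methyl (5S,6S)-5,6-dihydroxycyclohexa-1,3-diene-1-carboxylate, via the 3-endo-trimethylsilyl ether of 11 12 (not isolated)
Conditions: TMSCl, Et3N, THF, 0 °C, filter; LiHMDS, THF, −78 to −30 °C; AcOH; citric acid (cat.), MeOH, 0 °C
Reagents that add atoms: chlorotrimethylsilane, C[Si](C)(C)Cl (silyl group of 12 only)
Why: After transient O-silylation either C1 epimer gives the same ester enolate, which expels the strained allylic bridge oxygen from C2 (E1cB, retro-oxa-Michael opening of a 7-oxanorbornene-2-carboxylate) to give the conjugated dienoate with the bridge oxygen left on C5, trans to C6–O, and mild methanolysis removes the silyl group wherever it sits.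

Step 8
Reactants: 13 methyl (5S,6S)-5,6-dihydroxycyclohexa-1,3-diene-1-carboxylate
Product: 14 (1S,2S)-3-(hydroxymethyl)cyclohexa-3,5-diene-1,2-diol
Conditions: DIBAL-H (excess), CH2Cl2, −78 to −20 °C; Rochelle salt
Reagents that add atoms: none
Why: DIBAL-H reduces the conjugated ester in 1,2-fashion to the primary allylic alcohol at low temperature without touching the diene or the two carbinol centres.

Step 9
Reactants: 14 (1S,2S)-3-(hydroxymethyl)cyclohexa-3,5-diene-1,2-diol
Product: 15 [(5S,6S)-5-(benzoyloxy)-6-hydroxycyclohexa-1,3-dien-1-yl]methyl benzoate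
Conditions: BzCl (2.05 equiv), pyridine, CH2Cl2, −40 °C
Reagents that add atoms: benzoyl chloride, O=C(Cl)c1ccccc1
Why: Rate-controlled acylation: the primary C7 hydroxyl reacts first and, of the two secondary hydroxyls, C5–OH (flanked by the unsubstituted C4H) is acylated faster than C6–OH, which is crowded by the C1 side chain.

Step 10
Reactants: 15 [(5S,6S)-5-(benzoyloxy)-6-hydroxycyclohexa-1,3-dien-1-yl]methyl benzoate
Product: 16 (−)-pipoxide, [(1R,2R,3S,6S)-3-(benzoyloxy)-2-hydroxy-7-oxabicyclo[4.1.0]hept-4-en-1-yl]methyl benzoate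
Conditions: mCPBA (1.05 equiv), CH2Cl2, 0 °C; cold basic wash
Reagents that add atoms: 3-chloroperoxybenzoic acid, O=C(OO)c1cccc(Cl)c1
Why: The C6 hydroxyl hydrogen-bonds the peracid and delivers oxygen to the adjacent, more substituted C1=C2 bond on its own face (hydroxyl-directed Prilezhaev epoxidation), which sets C1 and C2 cis to C6–OH, while the C5 benzoate on the other face reinforces this choice.

Compound list
1 | 1,1-dimethoxypropan-2-one | CC(=O)C(OC)OC | starting material
2 | (R)-1-(naphthalen-2-yl)ethanol | C[C@@H](O)c1ccc2ccccc2c1 | starting material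
3 | 1-methoxy-1-[(R)-1-(naphthalen-2-yl)ethoxy]propan-2-one (acetal epimers) | CC(=O)C(OC)O[C@H](C)c1ccc2ccccc2c1 | intermediate
4 | triethyl({3-methoxy-3-[(R)-1-(naphthalen-2-yl)ethoxy]prop-1-en-2-yl}oxy)silane | C=C(O[Si](CC)(CC)CC)C(OC)O[C@H](C)c1ccc2ccccc2c1 | intermediate
5 | furan | c1ccoc1 | starting material
6 | (1S,2R,5S)-2-[(R)-1-(naphthalen-2-yl)ethoxy]-8-oxabicyclo[3.2.1]oct-6-en-3-one | C1C(=O)[C@H](O[C@H](C)c3ccc4ccccc4c3)[C@@H]2C=C[C@H]1O2 | intermediate
7 | C1-trifluoroacetyl derivative of 6 (not isolated) | O=C(C1C(=O)[C@H](O[C@H](C)c3ccc4ccccc4c3)[C@@H]2C=C[C@H]1O2)C(F)(F)F | intermediate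
8 | (1R,4R,5S)-2-diazo-4-[(R)-1-(naphthalen-2-yl)ethoxy]-8-oxabicyclo[3.2.1]oct-6-en-3-one | [N-]=[N+]=C1C(=O)[C@H](O[C@H](C)c3ccc4ccccc4c3)[C@@H]2C=C[C@H]1O2 | intermediate
9 | {(1R,3S,4S)-3-endo-[(R)-1-(naphthalen-2-yl)ethoxy]-7-oxabicyclo[2.2.1]hept-5-en-2-ylidene}methanone (ketene, not isolated) | O=C=C1[C@H]2C=C[C@H](O2)[C@H]1O[C@H](C)c3ccc4ccccc4c3 | intermediate
10 | methyl (1R,3S,4S)-3-endo-[(R)-1-(naphthalen-2-yl)ethoxy]-7-oxabicyclo[2.2.1]hept-5-ene-2-carboxylate (C1 epimers) | COC(=O)C1[C@H]2C=C[C@H](O2)[C@H]1O[C@H](C)c3ccc4ccccc4c3 | intermediate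
11 | methyl (1R,3S,4S)-3-endo-hydroxy-7-oxabicyclo[2.2.1]hept-5-ene-2-carboxylate (C1 epimers) | COC(=O)C1[C@H]2C=C[C@H](O2)[C@H]1O | intermediate
12 | methyl (1R,3S,4S)-3-endo-(trimethylsilyloxy)-7-oxabicyclo[2.2.1]hept-5-ene-2-carboxylate (not isolated) | COC(=O)C1[C@H]2C=C[C@H](O2)[C@H]1O[Si](C)(C)C | intermediate
13 | methyl (5S,6S)-5,6-dihydroxycyclohexa-1,3-diene-1-carboxylate | COC(=O)C1=CC=C[C@H](O)[C@H]1O | intermediate
14 | (1S,2S)-3-(hydroxymethyl)cyclohexa-3,5-diene-1,2-diol | OCC1=CC=C[C@H](O)[C@H]1O | intermediate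
15 | [(5S,6S)-5-(benzoyloxy)-6-hydroxycyclohexa-1,3-dien-1-yl]methyl benzoate | O=C(OCC1=CC=C[C@H](OC(=O)c2ccccc2)[C@H]1O)c1ccccc1 | intermediate
16 | (−)-pipoxide | O=C(OC[C@]12O[C@H]1C=C[C@H](OC(=O)c1ccccc1)[C@H]2O)c1ccccc1 | target

Total step count: 10. Longest linear sequence: 10.

Steps most likely to fail

Step 7. The C6 silyloxy group may be lost in place of the bridge oxygen, or the dienoate may eliminate further to the arene under the strong base. The fallback sets out from 11 and comes back at 14. It changes the acceptor from ester to aldehyde, so that an amine base suffices and the C6 hydroxyl stays free. DIBAL-H reduces 11 to the 2-(hydroxymethyl)-7-oxanorbornen-3-endo-ol F5. TEMPO/PhI(OAc)2 oxidises only the primary alcohol to the β-hydroxy aldehyde F6. DBU in CH2Cl2 at 0 °C opens the bridge to the (5S,6S)-dihydroxy dienal F7, and Luche reduction gives 14.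

Step 9. The two secondary hydroxyls may be poorly discriminated, or the benzoyl group may migrate from the C5 to the C6 oxygen under base. The fallback sets out from 14 and comes back at 15. It blocks the C6 oxygen in a temporary ring. PhB(OH)2 ties the C7 and C6 hydroxyls (a 1,3-diol) into the six-membered cyclic phenylboronate F8. BzCl/pyridine acylates the only free hydroxyl to give the C5-benzoyl boronate F9. Exchange with pinacol releases the C5-monobenzoate diol F10. Primary-selective benzoylation (BzCl, 1 equiv, collidine, −78 °C) then gives 15.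

Step 5. Insertion of the carbene into the O–H bond of methanol, or hydrogen abstraction after intersystem crossing, may compete with the 1,2-shift. The fallback sets out from 6 and comes back at 10. It contracts the ring by a halohydrin semipinacol (quasi-Favorskii) shift in place of a carbene.
- The kinetic lithium enolate of 6 is chlorinated with NCS, and the chloride is equilibrated with Et3N to the equatorial α′-chloro ketone F1.
- NaBH4/CeCl3 gives the chlorohydrin F2, whose C7–C6 bond is antiperiplanar to C1–Cl.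
- KH in THF triggers the shift of C6 to C1, with retention at C6 and loss of chloride, to the ring-contracted endo-aldehyde F3.
- Pinnick oxidation gives the carboxylic acid F4, and TMSCHN2 gives 10.

Further compounds
F1 | step 5 | equatorial C1-chloro derivative of 6 (4-chloro-2-alkoxy-8-oxabicyclo[3.2.1]oct-6-en-3-one) | Cl[C@@H]1C(=O)[C@H](O[C@H](C)c3ccc4ccccc4c3)[C@@H]2C=C[C@H]1O2
F2 | step 5 | chlorohydrin from F1 (carbinol epimers) | Cl[C@@H]1C(O)[C@H](O[C@H](C)c3ccc4ccccc4c3)[C@@H]2C=C[C@H]1O2
F3 | step 5 | 3-endo-[(R)-1-(naphthalen-2-yl)ethoxy]-7-oxabicyclo[2.2.1]hept-5-ene-2-endo-carbaldehyde | O=C[C@H]1[C@H]2C=C[C@H](O2)[C@H]1O[C@H](C)c3ccc4ccccc4c3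
F4 | step 5 | 3-endo-[(R)-1-(naphthalen-2-yl)ethoxy]-7-oxabicyclo[2.2.1]hept-5-ene-2-endo-carboxylic acid | OC(=O)[C@H]1[C@H]2C=C[C@H](O2)[C@H]1O[C@H](C)c3ccc4ccccc4c3
F5 | step 7 | (1R,3S,4S)-2-(hydroxymethyl)-7-oxabicyclo[2.2.1]hept-5-en-3-endo-ol | OCC1[C@H]2C=C[C@H](O2)[C@H]1O
F6 | step 7 | (1R,3S,4S)-3-endo-hydroxy-7-oxabicyclo[2.2.1]hept-5-ene-2-carbaldehyde | O=CC1[C@H]2C=C[C@H](O2)[C@H]1O
F7 | step 7 | (5S,6S)-5,6-dihydroxycyclohexa-1,3-diene-1-carbaldehyde | O=CC1=CC=C[C@H](O)[C@H]1O
F8 | step 9 | cyclic phenylboronate of the C7/C6 diol of 14 (C5–OH free) | c1ccccc1B2OCC3=CC=C[C@H](O)[C@H]3O2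
F9 | step 9 | C5 benzoate of F8 | c1ccccc1B2OCC3=CC=C[C@H](OC(=O)c4ccccc4)[C@H]3O2
F10 | step 9 | (1S,6S)-6-hydroxy-5-(hydroxymethyl)cyclohexa-2,4-dien-1-yl benzoate | OCC1=CC=C[C@H](OC(=O)c2ccccc2)[C@H]1O
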